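**Strategy.** Numbering the chain from the benzylic CH2 (C1) to the ester-bearing CMe2 (C15), the 16-membered lactone carries its ring oxygen on gem-dimethyl C15 directly beside the C14 carbinol, the signature of a carboxylic acid adding to the tertiary carbon of a 14,15-epoxide. The route therefore ends with an acid-promoted macrolactonisation in which the aryl carboxylic acid opens a (14S)-2,2-dimethyloxirane at C15, forging the O–C15 bond, closing the macrocycle and unveiling the C14 hydroxyl in one operation. Its precursor is an open-chain epoxy acid that already holds the bromocyclohexene, both C–Br stereocentres and the C11 carbinol (as triethylsilyl ether), with the phenol as silyl ether.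

Key step: step 15

Remark: locants C1–C15 (C2=C3 ring alkene, C6 ring CHBr, C7 quaternary carbon, C10 chain CHBr, C11 methyl carbinol, C14 carbinol) are used for all intermediates; the target is (6S,7S,10R,11S,14S), with the C6 bromine cis to the C7 methyl group.
Remark: in step 2 hydride delivery anti to the larger allyl group is assumed, which places the new hydroxyl cis to allyl.

Step 1
Reactants: 1 2-methylcyclohexane-1,3-dione
Product: 2 2-methyl-2-(prop-2-en-1-yl)cyclohexane-1,3-dione
Conditions: allyl bromide, 1 M aq. NaOH, 23 °C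
Reagents that add atoms: allyl bromide, C=CCBr
Why: C-alkylation of the stabilised 1,3-dione enolate by an allylic halide builds the quaternary carbon (later C7) as a prochiral centre flanked by the two carbonyls that become C6 and C2.

Step 2
Reactants: 2 2-methyl-2-(prop-2-en-1-yl)cyclohexane-1,3-dione
Product: 3 (2R,3R)-3-hydroxy-2-methyl-2-(prop-2-en-1-yl)cyclohexan-1-one
Conditions: (S)-2-methyl-CBS-oxazaborolidine (20 mol%), catecholborane, PhNEt2, toluene, −60 °C
Reagents that add atoms: none
Why: Corey–Bakshi–Shibata desymmetrising reduction, in which the oxazaborolidine picks one enantiotopic carbonyl and delivers hydride anti to the allyl group, should set the carbinol as (3R) with OH cis to allyl and thereby fix the quaternary centre as (2R).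

Step 3
Reactants: 3 (2R,3R)-3-hydroxy-2-methyl-2-(prop-2-en-1-yl)cyclohexan-1-one
Product: 4 (2S,3S)-3-bromo-2-methyl-2-(prop-2-en-1-yl)cyclohexan-1-one
Conditions: CBr4, PPh3, CH2Cl2, 0 → 40 °C
Reagents that add atoms: carbon tetrabromide, BrC(Br)(Br)Br
Why: Appel reaction, in which bromide displaces the oxyphosphonium group in an SN2 sense with inversion, should place bromine cis to the methyl group (3S), the adjacent ketone disfavouring cationic 1,2-shifts and the quaternary α-carbon excluding elimination toward the carbonyl.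

Step 4
Reactants: 4 (2S,3S)-3-bromo-2-methyl-2-(prop-2-en-1-yl)cyclohexan-1-one
Product: 5 (2S,3S)-3-bromo-2,6-dimethyl-2-(prop-2-en-1-yl)cyclohexan-1-one (C6 epimers)
Conditions: LiN(iPr)2, THF, −78 °C; MeI, −78 → −20 °C
Reagents that add atoms: iodomethane, CI
Why: Kinetic enolate alkylation at the only enolisable α-carbon installs the future C3 methyl group, and the new methine centre is inconsequential because it becomes sp2 in step 5.

Step 5
Reactants: 5 (2S,3S)-3-bromo-2,6-dimethyl-2-(prop-2-en-1-yl)cyclohexan-1-one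
Product: 6 (5S,6S)-5-bromo-2,6-dimethyl-6-(prop-2-en-1-yl)cyclohex-1-en-1-yl trifluoromethanesulfonate
Conditions: KN(SiMe3)2, THF, −78 → 0 °C; PhNTf2, 0 → 23 °C
Reagents that add atoms: N-phenylbis(trifluoromethanesulfonimide), O=S(=O)(N(c1ccccc1)S(=O)(=O)C(F)(F)F)C(F)(F)F
Why: O-sulfonylation of the single possible (tetrasubstituted) enolate gives the enol triflate regiospecifically, arming C2 for cross-coupling and keeping the ring alkene electron-poor through the brominating and oxidising steps ahead.

Step 6
Reactants: 6 (5S,6S)-5-bromo-2,6-dimethyl-6-(prop-2-en-1-yl)cyclohex-1-en-1-yl trifluoromethanesulfonate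
Product: 7 (5S,6S)-5-bromo-2,6-dimethyl-6-(4-oxobutyl)cyclohex-1-en-1-yl trifluoromethanesulfonate
Conditions: Rh(acac)(CO)2 (1 mol%), BiPhePhos (3 mol%), CO/H2 (1:1, 10 bar), toluene, 60 °C
Reagents that add atoms: carbon monoxide, [C-]#[O+]
Why: Linear-selective rhodium-catalysed hydroformylation of the only monosubstituted alkene adds C11 as an aldehyde, the tetrasubstituted enol triflate alkene and the alkyl bromide being inert to the catalyst.

Step 7
Reactants: 7 (5S,6S)-5-bromo-2,6-dimethyl-6-(4-oxobutyl)cyclohex-1-en-1-yl trifluoromethanesulfonate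
Product: 9 (5S,6S)-5-bromo-6-[(3R)-3-bromo-4-hydroxypentyl]-2,6-dimethylcyclohex-1-en-1-yl trifluoromethanesulfonate (both carbinol epimers), via α-bromo aldehyde 8 (not isolated)
Conditions: (R)-2-{bis[3,5-bis(trifluoromethyl)phenyl](trimethylsilyloxy)methyl}pyrrolidine (20 mol%), 4,4-dibromo-2,6-di-tert-butylcyclohexa-2,5-dien-1-one, PhCO2H (20 mol%), CH2Cl2/pentane, −40 °C; then MeMgBr (excess), Et2O, −78 °C; sat. aq. NH4Cl, −78 °C
Reagents that add atoms: 4,4-dibromo-2,6-di-tert-butylcyclohexa-2,5-dien-1-one, O=C1C(C(C)(C)C)=CC(Br)(Br)C=C1C(C)(C)C; methylmagnesium bromide, C[Mg]Br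
Why: Enamine-catalysed α-bromination of the aldehyde, in which the diarylprolinol silyl ether shields one enamine face, should set C10 as (R), and the labile bromo aldehyde is trapped at once by Grignard 1,2-addition to a carbinol whose configuration is erased in step 8.

Step 8
Reactants: 9 (5S,6S)-5-bromo-6-[(3R)-3-bromo-4-hydroxypentyl]-2,6-dimethylcyclohex-1-en-1-yl trifluoromethanesulfonate
Product: 10 (5S,6S)-5-bromo-6-[(3R)-3-bromo-4-oxopentyl]-2,6-dimethylcyclohex-1-en-1-yl trifluoromethanesulfonate
Conditions: Dess–Martin periodinane, NaHCO3, CH2Cl2, 0 → 23 °C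
Reagents that add atoms: none
Why: Dess–Martin oxidation under bicarbonate buffering gives the α-bromo methyl ketone without a base able to enolise and scramble the C10 bromide.

Step 9
Reactants: 10 (5S,6S)-5-bromo-6-[(3R)-3-bromo-4-oxopentyl]-2,6-dimethylcyclohex-1-en-1-yl trifluoromethanesulfonate; 11 5-bromo-2-methylpent-2-ene
Product: 13 (5S,6S)-5-bromo-6-[(3R,4S)-3-bromo-4-hydroxy-4,8-dimethylnon-7-en-1-yl]-2,6-dimethylcyclohex-1-en-1-yl trifluoromethanesulfonate, via homoprenylmagnesium bromide 12 (not isolated)
Conditions: 11, Mg, THF, 23 °C; then 10, toluene/Et2O, −78 °C; sat. aq. NH4Cl, −78 °C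
Reagents that add atoms: none
Why: Grignard 1,2-addition under Cornforth control, with C–Br and C=O dipoles opposed and attack on the ketone face flanked by the C10 hydrogen, should relay (10R) to the (11S) tertiary carbinol, and the cold quench prevents the anti bromohydrin alkoxide from closing to an epoxide.

Step 10
Reactants: 13 (5S,6S)-5-bromo-6-[(3R,4S)-3-bromo-4-hydroxy-4,8-dimethylnon-7-en-1-yl]-2,6-dimethylcyclohex-1-en-1-yl trifluoromethanesulfonate
Product: 14 (5S,6S)-5-bromo-6-[(3R,4S)-3-bromo-4,8-dimethyl-4-(triethylsilyloxy)non-7-en-1-yl]-2,6-dimethylcyclohex-1-en-1-yl trifluoromethanesulfonate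
Conditions: TESOTf, 2,6-lutidine, CH2Cl2, −78 → 0 °C
Reagents that add atoms: triethylsilyl trifluoromethanesulfonate, CC[Si](CC)(CC)OS(=O)(=O)C(F)(F)F
Why: Silylation of the hindered tertiary alcohol with a silyl triflate and a non-nucleophilic base masks O11, so that it can neither displace the C10 bromide in the basic epoxidation nor attack the future 14,15-epoxide in a 5-exo sense.

Step 11
Reactants: 14 (5S,6S)-5-bromo-6-[(3R,4S)-3-bromo-4,8-dimethyl-4-(triethylsilyloxy)non-7-en-1-yl]-2,6-dimethylcyclohex-1-en-1-yl trifluoromethanesulfonate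
Product: 15 (5S,6S)-5-bromo-6-{(3R,4S)-3-bromo-6-[(2S)-3,3-dimethyloxiran-2-yl]-4-methyl-4-(triethylsilyloxy)hexyl}-2,6-dimethylcyclohex-1-en-1-yl trifluoromethanesulfonate
Conditions: L-fructose-derived Shi ketone (ent-Shi ketone, 30 mol%), KHSO5 (as 2KHSO5·KHSO4·K2SO4), K2CO3, Bu4NHSO4, aq. Na2B4O7 buffer, MeCN/dimethoxymethane, 0 °C
Reagents that add atoms: potassium peroxymonosulfate, [K+].[O-]S(=O)(=O)OO
Why: Shi epoxidation, in which the chiral dioxirane transfers oxygen through a spiro transition state under catalyst control, should give the (14S) oxirane at the electron-rich trisubstituted alkene while the electron-poor enol triflate alkene is left alone.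

Step 12
Reactants: 16 4-hydroxy-3-methylbenzoic acid
Product: 17 tert-butyldimethylsilyl 4-(tert-butyldimethylsilyloxy)-3-methylbenzoate
Conditions: TBSCl (2.4 equiv), imidazole, DMF, 23 °C
Reagents that add atoms: tert-butyldimethylsilyl chloride, CC(C)(C)[Si](C)(C)Cl
Why: Silylation of both acidic hydroxyls gives the phenol ether and a silyl ester that is inert to organozinc and zerovalent palladium yet is later removed by mild carbonate without fluoride or strong acid.

Step 13
Reactants: 17 tert-butyldimethylsilyl 4-(tert-butyldimethylsilyloxy)-3-methylbenzoate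
Product: 18 tert-butyldimethylsilyl 3-(bromomethyl)-4-(tert-butyldimethylsilyloxy)benzoate
Conditions: N-bromosuccinimide, AIBN (5 mol%), PhCF3, 85 °C
Reagents that add atoms: N-bromosuccinimide, O=C1CCC(=O)N1Br
Why: Wohl–Ziegler radical bromination is confined to the single benzylic methyl group of the deactivated arene.

Step 14
Reactants: 15 (5S,6S)-5-bromo-6-{(3R,4S)-3-bromo-6-[(2S)-3,3-dimethyloxiran-2-yl]-4-methyl-4-(triethylsilyloxy)hexyl}-2,6-dimethylcyclohex-1-en-1-yl trifluoromethanesulfonate; 18 tert-butyldimethylsilyl 3-(bromomethyl)-4-(tert-butyldimethylsilyloxy)benzoate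
Product: 21 3-{[(5S,6S)-5-bromo-6-{(3R,4S)-3-bromo-6-[(2S)-3,3-dimethyloxiran-2-yl]-4-methyl-4-(triethylsilyloxy)hexyl}-2,6-dimethylcyclohex-1-en-1-yl]methyl}-4-(tert-butyldimethylsilyloxy)benzoic acid, via benzylzinc bromide 19 (not isolated), via coupled silyl ester 20 (not isolated)
Conditions: 18, Zn dust, LiCl, THF, 0 → 23 °C, solution decanted from excess Zn; then 15, Pd(OAc)2 (5 mol%), SPhos (10 mol%), THF, 23 → 40 °C; then K2CO3, MeOH/H2O, 0 °C, pH 5 phosphate buffer
Reagents that add atoms: none
Why: Negishi sp3–sp2 coupling, in which zerovalent palladium inserts into the enol triflate far faster than into the secondary alkyl bromides and the benzylzinc transfers the arylmethyl group to C2, is followed by brief carbonate hydrolysis of the silyl ester that leaves the aryl and tertiary silyl ethers, the epoxide and both bromides intact.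

Step 15
Reactants: 21 3-{[(5S,6S)-5-bromo-6-{(3R,4S)-3-bromo-6-[(2S)-3,3-dimethyloxiran-2-yl]-4-methyl-4-(triethylsilyloxy)hexyl}-2,6-dimethylcyclohex-1-en-1-yl]methyl}-4-(tert-butyldimethylsilyloxy)benzoic acid
Product: 22 (6S,7S,10R,11S,14S)-bromophycolide G 11-O-triethylsilyl ether, phenol O-tert-butyldimethylsilyl ether (16-membered lactone with free C14 hydroxyl)
Conditions: (±)-camphorsulfonic acid (0.2 equiv), 4 Å MS, CH2Cl2 (0.5 mM, slow addition of 21), 0 → 23 °C
Reagents that add atoms: none
Why: The sulfonic acid polarises the oxirane toward a tertiary, gem-dimethyl-stabilised cation at C15, and the carbonyl oxygen of the tethered aryl carboxylic acid captures it with loss of a proton, so the C14–O bond is never broken. The closest known reaction type is the Brønsted-acid-mediated Markovnikov opening of 2,2-dimethyl-3-alkyl oxiranes by carboxylic acids, here run intramolecularly at high dilution as a macrolactonisation. The single ring formed is the 16-membered lactone, closed in the endo sense by attack on the distal oxirane carbon, whereas the 15-membered exo alternative would need attack at the more hindered, less cation-stabilising secondary C14. No stereocentre is created, since C14 keeps the (S) configuration set by the Shi epoxidation and C15 is not stereogenic. The step needs regioselectivity for C15 and the carboxyl as sole nucleophile, which are secured by the gem-dimethyl group, by the triethylsilyl cap on O11 (its oxygen further deactivated by the vicinal bromine) and by the silylated phenol, while slow addition suppresses oligomerisation and sieves exclude water. The hindered tertiary ester thus arises by alkyl C–O bond formation, without any acyl activation.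

Step 16
Reactants: 22 (6S,7S,10R,11S,14S)-bromophycolide G 11-O-triethylsilyl ether, phenol O-tert-butyldimethylsilyl ether
Product: 23 bromophycolide G
Conditions: HF·pyridine, pyridine, THF, 0 → 23 °C
Reagents that add atoms: none
Why: Buffered fluoride desilylation should remove both silyl ethers without forming the C11 alkoxide, which would displace the anti C10 bromide, and without base that could shift the acyl group from O15 to O14.

**Compound list**

1 | 2-methylcyclohexane-1,3-dione | CC1C(=O)CCCC1=O | starting material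
2 | 2-methyl-2-(prop-2-en-1-yl)cyclohexane-1,3-dione | C=CCC1(C)C(=O)CCCC1=O | intermediate
3 | (2R,3R)-3-hydroxy-2-methyl-2-(prop-2-en-1-yl)cyclohexan-1-one (OH cis to allyl) | C=CC[C@]1(C)[C@H](O)CCCC1=O | intermediate
4 | (2S,3S)-3-bromo-2-methyl-2-(prop-2-en-1-yl)cyclohexan-1-one (Br cis to methyl) | C=CC[C@]1(C)[C@@H](Br)CCCC1=O | intermediate
5 | (2S,3S)-3-bromo-2,6-dimethyl-2-(prop-2-en-1-yl)cyclohexan-1-one (C6 epimers) | C=CC[C@]1(C)[C@@H](Br)CCC(C)C1=O | intermediate
6 | (5S,6S)-5-bromo-2,6-dimethyl-6-(prop-2-en-1-yl)cyclohex-1-en-1-yl trifluoromethanesulfonate | C=CC[C@]1(C)[C@@H](Br)CCC(C)=C1OS(=O)(=O)C(F)(F)F | intermediate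
7 | (5S,6S)-5-bromo-2,6-dimethyl-6-(4-oxobutyl)cyclohex-1-en-1-yl trifluoromethanesulfonate | O=CCCC[C@]1(C)[C@@H](Br)CCC(C)=C1OS(=O)(=O)C(F)(F)F | intermediate
8 | (5S,6S)-5-bromo-6-[(3R)-3-bromo-4-oxobutyl]-2,6-dimethylcyclohex-1-en-1-yl trifluoromethanesulfonate | O=C[C@H](Br)CC[C@]1(C)[C@@H](Br)CCC(C)=C1OS(=O)(=O)C(F)(F)F | intermediate
9 | (5S,6S)-5-bromo-6-[(3R)-3-bromo-4-hydroxypentyl]-2,6-dimethylcyclohex-1-en-1-yl trifluoromethanesulfonate (carbinol epimers) | CC(O)[C@H](Br)CC[C@]1(C)[C@@H](Br)CCC(C)=C1OS(=O)(=O)C(F)(F)F | intermediate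
10 | (5S,6S)-5-bromo-6-[(3R)-3-bromo-4-oxopentyl]-2,6-dimethylcyclohex-1-en-1-yl trifluoromethanesulfonate | CC(=O)[C@H](Br)CC[C@]1(C)[C@@H](Br)CCC(C)=C1OS(=O)(=O)C(F)(F)F | intermediate
11 | 5-bromo-2-methylpent-2-ene | CC(C)=CCCBr | starting material
12 | (4-methylpent-3-en-1-yl)magnesium bromide | CC(C)=CCC[Mg]Br | intermediate
13 | (5S,6S)-5-bromo-6-[(3R,4S)-3-bromo-4-hydroxy-4,8-dimethylnon-7-en-1-yl]-2,6-dimethylcyclohex-1-en-1-yl trifluoromethanesulfonate | CC(C)=CCC[C@](C)(O)[C@H](Br)CC[C@]1(C)[C@@H](Br)CCC(C)=C1OS(=O)(=O)C(F)(F)F | intermediate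
14 | (5S,6S)-5-bromo-6-[(3R,4S)-3-bromo-4,8-dimethyl-4-(triethylsilyloxy)non-7-en-1-yl]-2,6-dimethylcyclohex-1-en-1-yl trifluoromethanesulfonate | CC(C)=CCC[C@](C)(O[Si](CC)(CC)CC)[C@H](Br)CC[C@]1(C)[C@@H](Br)CCC(C)=C1OS(=O)(=O)C(F)(F)F | intermediate
15 | (5S,6S)-5-bromo-6-{(3R,4S)-3-bromo-6-[(2S)-3,3-dimethyloxiran-2-yl]-4-methyl-4-(triethylsilyloxy)hexyl}-2,6-dimethylcyclohex-1-en-1-yl trifluoromethanesulfonate | CC1(C)O[C@H]1CC[C@](C)(O[Si](CC)(CC)CC)[C@H](Br)CC[C@]2(C)[C@@H](Br)CCC(C)=C2OS(=O)(=O)C(F)(F)F | intermediate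
16 | 4-hydroxy-3-methylbenzoic acid | Cc1cc(ccc1O)C(O)=O | starting material
17 | tert-butyldimethylsilyl 4-(tert-butyldimethylsilyloxy)-3-methylbenzoate | Cc1cc(ccc1O[Si](C)(C)C(C)(C)C)C(=O)O[Si](C)(C)C(C)(C)C | intermediate
18 | tert-butyldimethylsilyl 3-(bromomethyl)-4-(tert-butyldimethylsilyloxy)benzoate | BrCc1cc(ccc1O[Si](C)(C)C(C)(C)C)C(=O)O[Si](C)(C)C(C)(C)C | intermediate
19 | {2-(tert-butyldimethylsilyloxy)-5-[(tert-butyldimethylsilyloxy)carbonyl]benzyl}zinc bromide | Br[Zn]Cc1cc(ccc1O[Si](C)(C)C(C)(C)C)C(=O)O[Si](C)(C)C(C)(C)C | intermediate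
20 | tert-butyldimethylsilyl ester of seco acid 21 | CC1(C)O[C@H]1CC[C@](C)(O[Si](CC)(CC)CC)[C@H](Br)CC[C@]2(C)[C@@H](Br)CCC(C)=C2Cc3cc(ccc3O[Si](C)(C)C(C)(C)C)C(=O)O[Si](C)(C)C(C)(C)C | intermediate
21 | 3-{[(5S,6S)-5-bromo-6-{(3R,4S)-3-bromo-6-[(2S)-3,3-dimethyloxiran-2-yl]-4-methyl-4-(triethylsilyloxy)hexyl}-2,6-dimethylcyclohex-1-en-1-yl]methyl}-4-(tert-butyldimethylsilyloxy)benzoic acid (seco epoxy acid) | CC1(C)O[C@H]1CC[C@](C)(O[Si](CC)(CC)CC)[C@H](Br)CC[C@]2(C)[C@@H](Br)CCC(C)=C2Cc3cc(ccc3O[Si](C)(C)C(C)(C)C)C(O)=O | intermediate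
22 | (6S,7S,10R,11S,14S)-bromophycolide G 11-O-triethylsilyl ether, phenol O-tert-butyldimethylsilyl ether (16-membered lactone, free C14 hydroxyl) | CC1=C2Cc3cc(ccc3O[Si](C)(C)C(C)(C)C)C(=O)OC(C)(C)[C@@H](O)CC[C@](C)(O[Si](CC)(CC)CC)[C@H](Br)CC[C@]2(C)[C@@H](Br)CC1 | intermediate
23 | bromophycolide G | CC1=C2Cc3cc(ccc3O)C(=O)OC(C)(C)[C@@H](O)CC[C@](C)(O)[C@H](Br)CC[C@]2(C)[C@@H](Br)CC1 | target

**Step count.** Total: 16 steps. Longest linear sequence: 14 steps (steps 1–11, 14, 15, 16); steps 12 and 13 prepare the arene fragment.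

**Steps most likely to fail**

Step 15 (macrolactonisation). At high dilution the activated oxirane may decay faster than the remote carboxyl can reach it: hydride shift to a ketone, elimination to an allylic alcohol, or 5-exo capture by the O11 silyl ether with loss of silicon. The fallback reverses the order of the two fragment unions, setting out from 15 and 18 and returning at 22. Bromide 18 is hydrolysed at the silyl ester (AcOH, THF/H2O, 23 °C) to 3-(bromomethyl)-4-(tert-butyldimethylsilyloxy)benzoic acid F1. An excess of this acid opens epoxy triflate 15 intermolecularly at C15 under camphorsulfonic acid catalysis at high concentration, where bimolecular capture can compete, giving the C15 tertiary benzoate with free C14 hydroxyl F2. Zinc insertion into the benzylic bromide (Zn, LiCl, THF, 0 °C) and an intramolecular Negishi coupling with the enol triflate (Pd(OAc)2, SPhos, THF, high dilution; organozinc halides tolerate a free secondary hydroxyl under this catalyst) then close the macrocycle at C1–C2 to give 22.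

Step 3 (bromination of the neopentyl carbinol). The oxyphosphonium intermediate may eliminate toward C4 or undergo ring-contracting acyl migration instead of being displaced, and substitution may be slow at a carbon next to a quaternary centre. The fallback separates activation from displacement, setting out from 3 and returning at 4. The alcohol is converted into the isolable sulfonate (1R,2R)-2-methyl-3-oxo-2-(prop-2-en-1-yl)cyclohexyl trifluoromethanesulfonate F3 (Tf2O, pyridine, CH2Cl2, −20 °C). This is then treated with Bu4NBr in toluene (0 → 23 °C), so that a poorly solvated bromide displaces a far better leaving group with the same inversion.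

Step 14 (Negishi coupling and ester unmasking). Lewis-acidic zinc halide may open or rearrange the 14,15-epoxide, transmetalation to the hindered tetrasubstituted alkenyl palladium may be slow, and the carbonate treatment may erode the aryl silyl ether. The fallback transfers the benzyl group from tin, setting out from 19 and 15 and returning at 20 and then 21. Zinc reagent 19 is quenched with Bu3SnCl to tert-butyldimethylsilyl 4-(tert-butyldimethylsilyloxy)-3-[(tributylstannyl)methyl]benzoate F4. This is coupled with 15 under salt-buffered Stille conditions free of Lewis acid (Pd2(dba)3, AsPh3, LiCl, N-methylpyrrolidone, 50 °C) to give 20, which is hydrolysed to 21 as before.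

**Further compounds**

F1 | step 15 | 3-(bromomethyl)-4-(tert-butyldimethylsilyloxy)benzoic acid | BrCc1cc(ccc1O[Si](C)(C)C(C)(C)C)C(O)=O
F2 | step 15 | C15 tertiary 3-(bromomethyl)-4-(tert-butyldimethylsilyloxy)benzoate of the (14S)-14,15-diol derived from 15 (free C14 hydroxyl, enol triflate retained) | BrCc1cc(ccc1O[Si](C)(C)C(C)(C)C)C(=O)OC(C)(C)[C@@H](O)CC[C@](C)(O[Si](CC)(CC)CC)[C@H](Br)CC[C@]2(C)[C@@H](Br)CCC(C)=C2OS(=O)(=O)C(F)(F)F
F3 | step 3 | (1R,2R)-2-methyl-3-oxo-2-(prop-2-en-1-yl)cyclohexyl trifluoromethanesulfonate | C=CC[C@]1(C)[C@H](OS(=O)(=O)C(F)(F)F)CCCC1=O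
F4 | step 14 | tert-butyldimethylsilyl 4-(tert-butyldimethylsilyloxy)-3-[(tributylstannyl)methyl]benzoate | CCCC[Sn](CCCC)(CCCC)Cc1cc(ccc1O[Si](C)(C)C(C)(C)C)C(=O)O[Si](C)(C)C(C)(C)C
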